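**Retrosynthetic overview**
- Target ⇒ its N5-unsubstituted 1,5-diazocan-2-one (C–N, N5–CH3), methylated last in the same flask.
- Eight-membered ring ⇒ transamidative ring expansion (amide C–N, N1–C2) of an N-(3-aminopropyl) beta-lactam, whose secondary amine comes from a reductive C–N coupling (N1–C8) of an N-(2-cyanoethyl) beta-lactam with N-(4-aminobutyl)benzamide.
- N-(2-cyanoethyl) beta-lactam ⇒ aza-Michael addition of (S)-4-phenylazetidin-2-one to acrylonitrile; the beta-lactam ⇒ cyclodehydration of (S)-3-amino-3-phenylpropanoic acid, the source of the stereocenter.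
- N-(4-aminobutyl)benzamide ⇒ mono-benzoylation of 1,4-diaminobutane with methyl benzoate.
- Ring order: the four-membered lactam first, then its expansion to the eight-membered diazocanone; both benzene rings are bought.

Assumption: the stereocenter in the SMILES is (S) at C4 of the diazocanone (N > phenyl > CH2 > H), the configuration of commercial (S)-3-amino-3-phenylpropanoic acid; equivalents and pressures are indicative.

**Route**

Step 1
Reactants: 1 1,4-diaminobutane; 2 methyl benzoate
Product: 3 N-(4-aminobutyl)benzamide
Conditions: 1 (6 equiv), neat, 110 °C, 16 h; excess 1 distilled off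
Reagents that add atoms: none
Why: Thermal ester aminolysis; the six-fold excess of the symmetrical diamine makes mono-acylation statistically dominant, and the amide nitrogen formed is no longer nucleophilic.

Step 2
Reactants: 4 (3S)-3-amino-3-phenylpropanoic acid
Product: 5 (4S)-4-phenylazetidin-2-one
Conditions: PPh3 (1.2 equiv), 2,2'-dipyridyl disulfide (1.2 equiv), MeCN (0.01 M), reflux
Reagents that add atoms: none
Why: Mukaiyama–Ohno oxidation–reduction condensation: the acid becomes its 2-pyridyl thioester, which is N-acylated intramolecularly at high dilution; no bond to the benzylic stereocenter is broken and it is not alpha to the carbonyl, so the S configuration of 4 is kept.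

Step 3
Reactants: 5 (4S)-4-phenylazetidin-2-one; 6 acrylonitrile
Product: 7 3-[(4S)-2-oxo-4-phenylazetidin-1-yl]propanenitrile
Conditions: 6 (1.5 equiv), KOtBu (10 mol%), THF, 0 °C to rt
Reagents that add atoms: none
Why: Base-catalysed aza-Michael addition (N-cyanoethylation) of the lactam N–H; the alpha-cyano carbanion formed deprotonates the next lactam, so catalytic base suffices, and the stereocenter is untouched.

Step 4
Reactants: 7 3-[(4S)-2-oxo-4-phenylazetidin-1-yl]propanenitrile; 3 N-(4-aminobutyl)benzamide
Product: 11 N-{4-[(4S)-5-methyl-2-oxo-4-phenyl-1,5-diazocan-1-yl]butyl}benzamide, via N-alkyl aldimine 8 (not isolated), via secondary amine 9 (not isolated), via NH-diazocanone 10 (not isolated)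
Conditions: 3 (1.5 equiv), Rh/C (5 wt% Rh, 5 mol% Rh), H2 (3 bar), MeOH, 25 °C; vent, 50 °C, 4 h; then 37% aq. HCHO (5 equiv), H2 (3 bar), 25 °C
Reagents that add atoms: formaldehyde (C=O)
Why: Proposed new method: a cross-reductive ring enlargement in which Rh/C half-hydrogenates the nitrile of 7 to an aldimine that the excess primary amine 3 intercepts (transimination, loss of NH3) to give aldimine 8, and hydrogenation then gives secondary amine 9; the nitrogen of 9 sits five atoms from the lactam carbonyl and adds to it through a six-membered tetrahedral intermediate that collapses with cleavage of the strained lactam C–N bond (new N1–C2 amide bond, four- to eight-membered ring, driven by release of beta-lactam strain) to give 10, which also removes the secondary amine before it can be alkylated again; formaldehyde and H2 then reductively methylate the only basic N–H left (N5) to give 11, the S stereocenter being neither deprotonated nor cleaved (Rh/C rather than Pd/C to spare the benzylic C–N bond); the closest known reaction types are the reductive N-alkylation of amines with nitriles over Rh/C and the cyanoethylation–hydrogenation–transamidation ring enlargement of lactams with primary amines (Zip reaction).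

**Compound list**
1 | 1,4-diaminobutane | NCCCCN | starting material
2 | methyl benzoate | COC(=O)c1ccccc1 | starting material
3 | N-(4-aminobutyl)benzamide | NCCCCNC(=O)c1ccccc1 | intermediate
4 | (3S)-3-amino-3-phenylpropanoic acid | N[C@@H](CC(=O)O)c1ccccc1 | starting material
5 | (4S)-4-phenylazetidin-2-one | O=C1C[C@@H](c2ccccc2)N1 | intermediate
6 | acrylonitrile | C=CC#N | starting material
7 | 3-[(4S)-2-oxo-4-phenylazetidin-1-yl]propanenitrile | N#CCCN1C(=O)C[C@H]1c1ccccc1 | intermediate
8 | N-[4-({3-[(4S)-2-oxo-4-phenylazetidin-1-yl]propylidene}amino)butyl]benzamide | O=C(NCCCCN=CCCN1C(=O)C[C@H]1c1ccccc1)c1ccccc1 | intermediate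
9 | N-[4-({3-[(4S)-2-oxo-4-phenylazetidin-1-yl]propyl}amino)butyl]benzamide | O=C(NCCCCNCCCN1C(=O)C[C@H]1c1ccccc1)c1ccccc1 | intermediate
10 | N-{4-[(4S)-2-oxo-4-phenyl-1,5-diazocan-1-yl]butyl}benzamide | N1CCCN(CCCCNC(=O)c2ccccc2)C(=O)C[C@H]1c1ccccc1 | intermediate
11 | N-{4-[(4S)-5-methyl-2-oxo-4-phenyl-1,5-diazocan-1-yl]butyl}benzamide | CN1CCCN(CCCCNC(=O)c2ccccc2)C(=O)C[C@H]1c1ccccc1 | target

**Step count**
Total steps: 4. Longest linear sequence: 3 (4 → 5 → 7 → 11); 3 is made in one step on a side branch.

**Steps most likely to fail**

Step 4 (the proposed new step). Risks: full reduction of the nitrile to the primary amine, which would ring-expand to the N1-unsubstituted diazocanone; partial arene saturation over Rh/C; slow ring expansion of 9. Fallback with known chemistry, setting out from 5 and coming back at 10: 5 is N-alkylated with 1-bromo-3-chloropropane (KOH, Bu4NBr, THF, rt) to (4S)-1-(3-chloropropyl)-4-phenylazetidin-2-one F1. Heating F1 with 3, NaI and K2CO3 in MeCN at 80 °C gives 9 by substitution, which ring-expands in the flask to 10, isolated here. 10 is then methylated to 11 with HCHO/HCO2H at 80 °C (Eschweiler–Clarke).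

Step 2. Risk: oligomerisation of the free amino acid instead of four-membered ring closure. Fallback, setting out from 4 and coming back at 5: esterification of 4 (EtOH, SOCl2, reflux; NaHCO3 work-up) gives ethyl (3S)-3-amino-3-phenylpropanoate F2. F2 is cyclised with tBuMgCl (3 equiv, THF, 0 °C) in a Breckpot-type Grignard lactamisation to 5.

Step 3. Risk: anionic polymerisation of acrylonitrile or base-induced lactam cleavage. Fallback, setting out from 4 and coming back at 7, with the N-substituent installed before ring closure: 4 is cyanoethylated (acrylonitrile, Et3N, MeOH–H2O, 40 °C) to (3S)-3-[(2-cyanoethyl)amino]-3-phenylpropanoic acid F3. F3 is cyclodehydrated with 2-chloro-1-methylpyridinium iodide and Et3N in MeCN at reflux under high dilution to 7.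

**Further compounds**
F1 | step 4 | (4S)-1-(3-chloropropyl)-4-phenylazetidin-2-one | ClCCCN1C(=O)C[C@H]1c1ccccc1
F2 | step 2 | ethyl (3S)-3-amino-3-phenylpropanoate | CCOC(=O)C[C@H](N)c1ccccc1
F3 | step 3 | (3S)-3-[(2-cyanoethyl)amino]-3-phenylpropanoic acid | N#CCCN[C@@H](CC(=O)O)c1ccccc1
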